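**Plan**
- **Cuts:** the C2 hydroxyl is masked as an isopropyl ether and the quinone is traced back to its hydroquinone. The ring is then cut at C4–C5 (electrocyclic closure) and at C1–C6 (carbonyl addition), and the side chain at C3–C1' (Grignard addition).
- **Enabling feature:** ring atoms C1(=O)–C2(O)–C3(docosyl)–C4(=O) are four contiguous carbons with the connectivity and oxidation level of a 3-alkyl-4-alkoxycyclobutene-1,2-dione. C5(OMe)=C6(H) is a two-carbon enol ether, and the para oxygens at C1 and C4 are what a carbinol carbon and a ketene carbon turn into.
- **Forward order:** the four-membered ring is bought as diisopropyl squarate. The C22 chain is attached first and the methoxyvinyl unit second, and heating then expands the small ring into the only ring of the target. Oxidation and loss of isopropyl finish the synthesis.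
- **Stereochemistry:** the target has none, and the carbinol centres and the Z enol ether on the way are transient. Regiocontrol takes the place of stereocontrol and is settled in the carbonyl addition of step 5.

Key step: step 6

Remark: the target has no stereocentre and no configurable double bond, so it is one achiral compound and "single enantiomer" reduces to the correct constitution. The side chain read from the SMILES is an unbranched C22 (docosyl) chain.

**Step 1**
Reactants: 1 1-bromodocosane
Product: 2 docosylmagnesium bromide (titrated THF solution, kept warm and used directly)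
Conditions: Mg turnings, BrCH2CH2Br (cat.), THF, 50 °C
Reagents that add atoms: magnesium, [Mg]
Why: Classical Grignard formation by insertion of activated magnesium into a primary C–Br bond, with warm THF keeping the waxy bromide and its reagent dissolved and slow addition limiting Wurtz coupling.

**Step 2**
Reactants: 2 docosylmagnesium bromide; 3 diisopropyl squarate (3,4-diisopropoxycyclobut-3-ene-1,2-dione)
Product: 4 4-docosyl-4-hydroxy-2,3-diisopropoxycyclobut-2-en-1-one (racemic)
Conditions: THF, −40 → 0 °C (warm solution of 2 added slowly to 3); sat. aq NH4Cl
Reagents that add atoms: none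
Why: 1,2-Addition of a Grignard reagent to one of the two equivalent carbonyl groups of a dialkyl squarate, which should stop after one addition because the magnesium alkoxide deactivates the remaining vinylogous ester carbonyl; the new carbinol centre is racemic and vanishes in step 3.

**Step 3**
Reactants: 4 4-docosyl-4-hydroxy-2,3-diisopropoxycyclobut-2-en-1-one
Product: 5 3-docosyl-4-isopropoxycyclobut-3-ene-1,2-dione
Conditions: conc. HCl (cat.), CH2Cl2, rt
Reagents that add atoms: none
Why: Acid-catalysed vinylogous hydrolysis with 1,3-carbonyl transposition, the standard conversion of squarate adducts into alkylcyclobutenediones, in which the tertiary carbinol ionises to an alkoxy-stabilised cyclobutenyl cation, water returns at the distal alkoxy carbon and the hemiketal releases isopropanol.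

**Step 4**
Reactants: 6 bromoacetaldehyde dimethyl acetal (2-bromo-1,1-dimethoxyethane)
Product: 8 (Z)-1-bromo-2-methoxyethene, via 1,2-dibromo-1-methoxyethane 7 (not isolated)
Conditions: AcBr, ZnBr2 (cat.), CH2Cl2, 0 → 40 °C; then i-Pr2NEt, 0 °C → rt; fractional distillation
Reagents that add atoms: none
Why: Acyl halide cleavage of an acetal to the α-bromo ether followed by amine-induced dehydrobromination, the classical entry to 2-bromovinyl ethers, in which the activated α-bromide leaves with a proton of the CH2Br group and the Z isomer should prevail because it is also the more stable one (cis effect of two vicinal electronegative groups), distillation enriching it further.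

**Step 5**
Reactants: 8 (Z)-1-bromo-2-methoxyethene; 5 3-docosyl-4-isopropoxycyclobut-3-ene-1,2-dione
Product: 10 2-docosyl-4-hydroxy-3-isopropoxy-4-[(Z)-2-methoxyvinyl]cyclobut-2-en-1-one (racemic), via (Z)-2-methoxyvinyllithium 9 (not isolated)
Conditions: 8, n-BuLi, Et2O, −78 °C; then 5 in THF, −78 → −60 °C; aq NH4Cl–NH3 buffer (pH 8); quick filtration through Et3N-deactivated SiO2
Reagents that add atoms: none
Why: Bromine–lithium exchange with retention of geometry gives the O–Li-chelated Z reagent, whose syn arrangement of lithium and methoxy slows β-elimination, and its 1,2-addition should go to the carbonyl next to the isopropoxy-bearing carbon because the other carbonyl is the deactivated end of the vinylogous ester i-PrO–C=C–C=O; the carbinol centre forms racemic and is erased in step 6.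

**Step 6**
Reactants: 10 2-docosyl-4-hydroxy-3-isopropoxy-4-[(Z)-2-methoxyvinyl]cyclobut-2-en-1-one
Product: 13 3-docosyl-2-isopropoxy-5-methoxybenzene-1,4-diol, via dienylketene 11 (not isolated), via 6-methoxycyclohexadienone 12 (not isolated)
Conditions: PhMe (degassed, dilute), 110 °C, Ar, base-washed glassware
Reagents that add atoms: none
Why: This is the Moore rearrangement of a 4-alkenyl-4-hydroxycyclobutenone, with β-substituted vinyl groups inside its known scope: strain release drives a conrotatory 4π opening of the C(=O)–C(OH) bond of 10 to dienylketene 11. The ketene carbon then bonds to the methoxy-bearing vinyl terminus in a thermal disrotatory 6π electrocyclisation, which forms the C4–C5 bond of the target and closes its only ring as dienone 12. The step needs inward rotation of the vinyl arm, and the substrate secures it because the donor hydroxyl on the same carbon prefers to rotate outward, while any ketene of the wrong geometry can only revert through the reversible opening. The Z-methoxy group lies on the inner face of the closing terminus, but its partner is an sp ketene carbon with no inward substituent, so closure should remain fast. A proton shift from the CH(OMe) carbon of 12 to the neighbouring carbonyl oxygen gives arene 13 and wipes out the one new stereocentre and the alkene geometry, so no stereocontrol is called for; acid-free, degassed conditions favour this enolisation over loss of methanol. Regiochemistry is inherited from 10: the ketene carbon is the one attached to the docosyl-bearing carbon, so OMe ends next to the C4 oxygen and H next to the C1 oxygen.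

**Step 7**
Reactants: 13 3-docosyl-2-isopropoxy-5-methoxybenzene-1,4-diol (crude, kept under Ar)
Product: 14 3-docosyl-2-isopropoxy-5-methoxy-1,4-benzoquinone
Conditions: Ag2O, K2CO3, PhMe–Et2O, rt
Reagents that add atoms: none
Why: Mild two-electron oxidation of an electron-rich hydroquinone to the 1,4-benzoquinone with silver(I) oxide, under non-acidic conditions that leave both alkoxy groups untouched.

**Step 8**
Reactants: 14 3-docosyl-2-isopropoxy-5-methoxy-1,4-benzoquinone
Product: 15 3-docosyl-2-hydroxy-5-methoxy-1,4-benzoquinone (target)
Conditions: BCl3 (1.2 equiv), CH2Cl2, −78 → −20 °C; then H2O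
Reagents that add atoms: none
Why: Lewis-acid ether cleavage in which boron binds the C1 carbonyl/C2 ether oxygen pair and the secondary isopropyl group departs by an SN1-like C–O heterolysis far faster than chloride can attack a methyl group by SN2, so that about one equivalent at low temperature should spare the methyl vinylogous ester.

**Compound list**
1 | 1-bromodocosane | CCCCCCCCCCCCCCCCCCCCCCBr | starting material
2 | docosylmagnesium bromide | CCCCCCCCCCCCCCCCCCCCCC[Mg]Br | intermediate
3 | diisopropyl squarate (3,4-diisopropoxycyclobut-3-ene-1,2-dione) | CC(C)OC1=C(OC(C)C)C(=O)C1=O | starting material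
4 | 4-docosyl-4-hydroxy-2,3-diisopropoxycyclobut-2-en-1-one (racemic) | CCCCCCCCCCCCCCCCCCCCCCC1(O)C(OC(C)C)=C(OC(C)C)C1=O | intermediate
5 | 3-docosyl-4-isopropoxycyclobut-3-ene-1,2-dione | CCCCCCCCCCCCCCCCCCCCCCC1=C(OC(C)C)C(=O)C1=O | intermediate
6 | bromoacetaldehyde dimethyl acetal (2-bromo-1,1-dimethoxyethane) | COC(CBr)OC | starting material
7 | 1,2-dibromo-1-methoxyethane (racemic, not isolated) | COC(Br)CBr | intermediate
8 | (Z)-1-bromo-2-methoxyethene | CO/C=C\Br | intermediate
9 | (Z)-2-methoxyvinyllithium (not isolated) | [Li]/C=C\OC | intermediate
10 | 2-docosyl-4-hydroxy-3-isopropoxy-4-[(Z)-2-methoxyvinyl]cyclobut-2-en-1-one (racemic) | CCCCCCCCCCCCCCCCCCCCCCC1=C(OC(C)C)C(O)(/C=C\OC)C1=O | intermediate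
11 | (3Z,5Z)-2-docosyl-4-hydroxy-3-isopropoxy-6-methoxyhexa-1,3,5-trien-1-one (dienylketene, not isolated) | CCCCCCCCCCCCCCCCCCCCCCC(=C=O)/C(OC(C)C)=C(/O)\C=C/OC | intermediate
12 | 2-docosyl-4-hydroxy-3-isopropoxy-6-methoxycyclohexa-2,4-dien-1-one (racemic, not isolated) | CCCCCCCCCCCCCCCCCCCCCCC1=C(OC(C)C)C(O)=CC(OC)C1=O | intermediate
13 | 3-docosyl-2-isopropoxy-5-methoxybenzene-1,4-diol | CCCCCCCCCCCCCCCCCCCCCCc1c(O)c(OC)cc(O)c1OC(C)C | intermediate
14 | 3-docosyl-2-isopropoxy-5-methoxy-1,4-benzoquinone | CCCCCCCCCCCCCCCCCCCCCCC1=C(OC(C)C)C(=O)C=C(OC)C1=O | intermediate
15 | 3-docosyl-2-hydroxy-5-methoxy-1,4-benzoquinone | CCCCCCCCCCCCCCCCCCCCCCC1=C(O)C(=O)C=C(OC)C1=O | target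

**Step count**
- Total step count: 8.
- Longest linear sequence: 7 steps, from 1-bromodocosane 1 through steps 1, 2, 3, 5, 6, 7 and 8. Step 4 is a one-step side branch.

**Steps most likely to fail**

**Step 6.**
- **Risk:** the cyclohexadienone may expel methanol, pushed by the para hydroxyl, faster than it enolises. The hydroxy enol ether may also ionise and transpose before the four-membered ring opens.
- **Fallback:** the ring expansion is kept, but the methoxy group is installed after the ring exists. It sets out from 5.
- Vinylmagnesium bromide (THF, −78 °C) adds to the same carbonyl to give 2-docosyl-4-ethenyl-4-hydroxy-3-isopropoxycyclobut-2-en-1-one F1.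
- Heating in toluene gives 3-docosyl-2-isopropoxybenzene-1,4-diol F2, and silver(I) oxide gives 2-docosyl-3-isopropoxy-1,4-benzoquinone F3.
- ZnCl2-promoted conjugate addition of methanol (MeOH, air or Ag2O as terminal oxidant) should then attack C5. This is the β-carbon of the enone whose carbonyl (C1) is not deactivated by vinylogous donation from the isopropoxy group.
- The adduct is oxidised in the same flask, and the route is rejoined at 14.

**Step 5.**
- **Risk:** dehydrobromination of the bromide and loss of lithium methoxide from the reagent may compete with the exchange, so the vinyl nucleophile is under-delivered. The long-chain dione may also fall out of solution at low temperature before it is consumed.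
- **Fallback:** a robust acetylide replaces the vinyl anion and the alkene is made afterwards. It sets out from 8 and 5.
- Two equivalents of lithium diethylamide (THF, −78 → 0 °C) bring about anti elimination of HBr, since H and Br are trans in the Z bromide. They also deprotonate the methoxyacetylene formed, giving lithium methoxyacetylide F4.
- F4 adds at −78 °C to the carbonyl next to the isopropoxy-bearing carbon of 5 to give 2-docosyl-4-hydroxy-3-isopropoxy-4-(methoxyethynyl)cyclobut-2-en-1-one F5.
- Lindlar semi-hydrogenation (H2, quinoline, EtOAc, rt) delivers hydrogen syn to the ynol ether while the tetrasubstituted ring alkene stays inert. The route is rejoined at 10.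

**Step 8.**
- **Risk:** chelation-assisted loss of the methyl group alongside the isopropyl group, or exchange of the C5 alkoxy group, may erode the differentiation of the two oxygens.
- **Fallback:** differentiation by protecting group is given up in favour of differentiation by sterics. It sets out from 14.
- Excess BBr3 (CH2Cl2, −78 °C → rt) removes both alkyl groups to give 3-docosyl-2,5-dihydroxy-1,4-benzoquinone F6.
- Acid-catalysed vinylogous Fischer esterification (MeOH, cat. H2SO4, reflux) should methylate only an oxygen-bearing carbon next to the ring C–H. Addition–elimination of methanol at the carbons flanked by the docosyl chain is hindered.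
- The two unhindered positions are equivalent through tautomerism, so a single monomethyl ether is expected, and the route is rejoined at 15.

**Further compounds**
F1 | step 6 | 2-docosyl-4-ethenyl-4-hydroxy-3-isopropoxycyclobut-2-en-1-one (racemic) | CCCCCCCCCCCCCCCCCCCCCCC1=C(OC(C)C)C(O)(C=C)C1=O
F2 | step 6 | 3-docosyl-2-isopropoxybenzene-1,4-diol | CCCCCCCCCCCCCCCCCCCCCCc1c(O)ccc(O)c1OC(C)C
F3 | step 6 | 2-docosyl-3-isopropoxy-1,4-benzoquinone | CCCCCCCCCCCCCCCCCCCCCCC1=C(OC(C)C)C(=O)C=CC1=O
F4 | step 5 | lithium methoxyacetylide | [Li]C#COC
F5 | step 5 | 2-docosyl-4-hydroxy-3-isopropoxy-4-(methoxyethynyl)cyclobut-2-en-1-one (racemic) | CCCCCCCCCCCCCCCCCCCCCCC1=C(OC(C)C)C(O)(C#COC)C1=O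
F6 | step 8 | 3-docosyl-2,5-dihydroxy-1,4-benzoquinone | CCCCCCCCCCCCCCCCCCCCCCC1=C(O)C(=O)C=C(O)C1=O
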